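**Retrosynthetic overview**
- Dodoviscin G is reached by acid removal of three MOM ethers and one TBS ether from a fully protected 3-methoxyflavone, itself made by O-methylation of a flavonol.
- Ring C (the pyranone) is the only ring built, and it is built last, by Algar–Flynn–Oyamada oxidative cyclisation of a 2'-hydroxychalcone.
- The chalcone comes from an intermolecular Claisen–Schmidt aldol condensation of a ring A acetophenone with a ring B benzaldehyde; this makes the future C2–C3 bond.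
- Ring A ketone: 2-methoxyresorcinol, bis-MOM protection, Ir-catalysed C5 borylation/oxidation, O-benzylation, ortho-lithiation/acetylation, hydrogenolysis. The benzyl group marks the ring-closing oxygen, so the 6-OMe pattern is unambiguous.
- Ring B aldehyde: 3-bromo-4-hydroxybenzaldehyde, O-allylation/Claisen rearrangement, allyl converted to the (E)-CH2CH=C(Me)CH2OTBS chain (oxidative cleavage, stabilised Wittig, reduction), then Br replaced by prenyl through an arylcopper.

Assumption: the target has no stereocentre, so "single enantiomer" is read as the single (E)-isomer of the 4-hydroxy-3-methylbut-2-enyl chain given in the SMILES.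

Abbreviations: MOM = methoxymethyl; TBS = tert-butyldimethylsilyl; TBSO = tert-butyldimethylsilyloxy; Ar = 3-[(2E)-4-(TBSO)-3-methylbut-2-en-1-yl]-4-(methoxymethoxy)-5-(3-methylbut-2-en-1-yl)phenyl, the ring B aryl group of the aldehyde made in step 16.

**Ring A ketone**

Step 1
Reactants: 1 2-methoxybenzene-1,3-diol (2-methoxyresorcinol)
Product: 2 2-methoxy-1,3-bis(methoxymethoxy)benzene
Conditions: NaH (2.5 equiv), MOMCl (2.4 equiv), DMF, 0 °C → rt
Reagents that add atoms: chloromethyl methyl ether (MOMCl), COCCl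
Why: Double Williamson O-alkylation of the sodium phenoxides gives the bis-MOM ether, which tolerates every later basic, organometallic and peroxide step.

Step 2
Reactants: 2 2-methoxy-1,3-bis(methoxymethoxy)benzene
Product: 3 2-[4-methoxy-3,5-bis(methoxymethoxy)phenyl]-4,4,5,5-tetramethyl-1,3,2-dioxaborolane
Conditions: [Ir(OMe)(cod)]2 (1.5 mol%), 4,4'-di-tert-butyl-2,2'-bipyridine (3 mol%), B2pin2 (1.0 equiv), THF, 80 °C
Reagents that add atoms: bis(pinacolato)diboron, CC1(C)OB(OC1(C)C)B1OC(C)(C)C(C)(C)O1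
Why: Iridium-catalysed aromatic C–H borylation is sterically controlled, so only C5, the one C–H with no ortho substituent, reacts.

Step 3
Reactants: 3 2-[4-methoxy-3,5-bis(methoxymethoxy)phenyl]-4,4,5,5-tetramethyl-1,3,2-dioxaborolane
Product: 4 4-methoxy-3,5-bis(methoxymethoxy)phenol
Conditions: 30% H2O2, aq NaOH, THF, 0 °C; then aq Na2S2O3
Reagents that add atoms: hydrogen peroxide, OO
Why: Alkaline peroxide oxidation of the aryl boronate (1,2-aryl shift from boron to oxygen) gives the phenol at the same position.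

Step 4
Reactants: 4 4-methoxy-3,5-bis(methoxymethoxy)phenol
Product: 5 5-(benzyloxy)-2-methoxy-1,3-bis(methoxymethoxy)benzene
Conditions: BnBr (1.2 equiv), K2CO3 (2 equiv), DMF, rt, N2
Reagents that add atoms: benzyl bromide, BrCc1ccccc1
Why: Williamson ether synthesis marks this one oxygen with a hydrogenolysable benzyl group that is orthogonal to the MOM ethers.

Step 5
Reactants: 5 5-(benzyloxy)-2-methoxy-1,3-bis(methoxymethoxy)benzene
Product: 7 1-[6-(benzyloxy)-3-methoxy-2,4-bis(methoxymethoxy)phenyl]ethan-1-one, via aryllithium 6 (not isolated)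
Conditions: n-BuLi (1.2 equiv), TMEDA (1.2 equiv), THF, 0 °C, 1 h; then N-methoxy-N-methylacetamide (1.5 equiv), −78 °C → rt; then H2O
Reagents that add atoms: N-methoxy-N-methylacetamide, CC(=O)N(C)OC
Why: Directed ortho-metalation can only occur at the two symmetry-equivalent C–H positions flanked by OBn and OMOM, and Weinreb amide acylation stops at the methyl ketone through its chelated tetrahedral adduct.

Step 6
Reactants: 7 1-[6-(benzyloxy)-3-methoxy-2,4-bis(methoxymethoxy)phenyl]ethan-1-one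
Product: 8 1-[6-hydroxy-3-methoxy-2,4-bis(methoxymethoxy)phenyl]ethan-1-one
Conditions: H2 (1 atm), Pd/C (10 wt% Pd), EtOAc, rt
Reagents that add atoms: none
Why: Catalytic hydrogenolysis cleaves only the benzyl ether (no alkene is present yet) and frees the chelated ortho-hydroxyl that later becomes the pyranone oxygen.

**Ring B aldehyde**

Step 7
Reactants: 9 3-bromo-4-hydroxybenzaldehyde
Product: 10 3-bromo-4-(prop-2-en-1-yloxy)benzaldehyde
Conditions: allyl bromide (1.3 equiv), K2CO3 (2 equiv), DMF, rt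
Reagents that add atoms: allyl bromide, C=CCBr
Why: Williamson O-allylation of the acidic bromophenol sets up the Claisen rearrangement.

Step 8
Reactants: 10 3-bromo-4-(prop-2-en-1-yloxy)benzaldehyde
Product: 11 3-bromo-4-hydroxy-5-(prop-2-en-1-yl)benzaldehyde
Conditions: N,N-diethylaniline, 200 °C, Ar, 6 h
Reagents that add atoms: none
Why: Aromatic Claisen rearrangement ([3,3]-sigmatropic shift, then tautomerisation) delivers the allyl group to the only free ortho position, because the other ortho site carries Br and the para site carries CHO.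

Step 9
Reactants: 11 3-bromo-4-hydroxy-5-(prop-2-en-1-yl)benzaldehyde
Product: 12 3-bromo-4-(methoxymethoxy)-5-(prop-2-en-1-yl)benzaldehyde
Conditions: MOMCl (1.5 equiv), K2CO3 (2.5 equiv), acetone, rt
Reagents that add atoms: chloromethyl methyl ether (MOMCl), COCCl
Why: O-alkylation of the hindered but acidic phenoxide with the small, reactive MOMCl gives a base-stable ether.

Step 10
Reactants: 12 3-bromo-4-(methoxymethoxy)-5-(prop-2-en-1-yl)benzaldehyde
Product: 13 2-[3-bromo-4-(methoxymethoxy)-5-(prop-2-en-1-yl)phenyl]-1,3-dioxolane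
Conditions: TMSOCH2CH2OTMS (1.5 equiv), TMSOTf (2 mol%), CH2Cl2, −78 → −20 °C; pyridine quench
Reagents that add atoms: 1,2-bis(trimethylsilyloxy)ethane, C[Si](C)(C)OCCO[Si](C)(C)C
Why: Noyori acetalisation under aprotic, low-temperature TMSOTf catalysis masks the aldehyde for the ylide, hydride and organolithium steps without cleaving the aryl MOM ether.

Step 11
Reactants: 13 2-[3-bromo-4-(methoxymethoxy)-5-(prop-2-en-1-yl)phenyl]-1,3-dioxolane
Product: 15 2-[3-bromo-5-(1,3-dioxolan-2-yl)-2-(methoxymethoxy)phenyl]acetaldehyde, via diol 14 (not isolated)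
Conditions: OsO4 (2 mol%), NaIO4 (4 equiv), 2,6-lutidine (2 equiv), 1,4-dioxane/H2O 3:1, rt; crude product used at once
Reagents that add atoms: osmium tetroxide, O=[Os](=O)(=O)=O (catalytic oxygen carrier); sodium periodate, [Na+].[O-]I(=O)(=O)=O (stoichiometric oxidant)
Why: Lemieux–Johnson oxidative cleavage (dihydroxylation, then periodate glycol cleavage, lutidine-buffered) converts the only alkene into the arylacetaldehyde under near-neutral conditions that spare both acetals.

Step 12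
Reactants: 15 2-[3-bromo-5-(1,3-dioxolan-2-yl)-2-(methoxymethoxy)phenyl]acetaldehyde
Product: 16 ethyl (2E)-4-[3-bromo-5-(1,3-dioxolan-2-yl)-2-(methoxymethoxy)phenyl]-2-methylbut-2-enoate
Conditions: Ph3P=C(CH3)CO2Et (1.3 equiv), CH2Cl2, rt
Reagents that add atoms: ethyl 2-(triphenylphosphoranylidene)propanoate, CCOC(=O)C(C)=P(c1ccccc1)(c1ccccc1)c1ccccc1
Why: Wittig olefination with this stabilised α-methyl ylide gives the (E)-trisubstituted enoate (typically >95:5), which fixes the side-chain double-bond geometry of the target.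

Step 13
Reactants: 16 ethyl (2E)-4-[3-bromo-5-(1,3-dioxolan-2-yl)-2-(methoxymethoxy)phenyl]-2-methylbut-2-enoate
Product: 17 (2E)-4-[3-bromo-5-(1,3-dioxolan-2-yl)-2-(methoxymethoxy)phenyl]-2-methylbut-2-en-1-ol
Conditions: i-Bu2AlH (2.5 equiv), CH2Cl2, −78 °C; aqueous potassium sodium tartrate
Reagents that add atoms: none
Why: 1,2-Reduction of the enoate by the aluminium hydride at low temperature gives the allylic alcohol without touching the alkene geometry, the aryl bromide or the acetals.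

Step 14
Reactants: 17 (2E)-4-[3-bromo-5-(1,3-dioxolan-2-yl)-2-(methoxymethoxy)phenyl]-2-methylbut-2-en-1-ol
Product: 18 tert-butyl{[(2E)-4-[3-bromo-5-(1,3-dioxolan-2-yl)-2-(methoxymethoxy)phenyl]-2-methylbut-2-en-1-yl]oxy}dimethylsilane
Conditions: TBSCl (1.2 equiv), imidazole (2 equiv), DMF, rt
Reagents that add atoms: tert-butyldimethylsilyl chloride, CC(C)(C)[Si](C)(C)Cl
Why: Silylation of the primary allylic alcohol gives an ether that withstands organolithium, hydroxide and alkaline peroxide and leaves under the same acid as the MOM groups.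

Step 15
Reactants: 18 tert-butyl{[(2E)-4-[3-bromo-5-(1,3-dioxolan-2-yl)-2-(methoxymethoxy)phenyl]-2-methylbut-2-en-1-yl]oxy}dimethylsilane
Product: 21 2-{3-[(2E)-4-(TBSO)-3-methylbut-2-en-1-yl]-4-(methoxymethoxy)-5-(3-methylbut-2-en-1-yl)phenyl}-1,3-dioxolane, via aryllithium 19 (not isolated), via arylcopper 20 (not isolated)
Conditions: n-BuLi (1.05 equiv), THF, −78 °C, 20 min; CuBr·SMe2 (1.1 equiv), −78 → −40 °C; prenyl bromide (1.5 equiv), −78 → 0 °C
Reagents that add atoms: prenyl bromide (1-bromo-3-methylbut-2-ene), CC(C)=CCBr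
Why: Bromine–lithium exchange is fast and site-specific at −78 °C, and the derived arylcopper undergoes allylic substitution on prenyl bromide at the unhindered primary carbon to give the linear prenyl group.

Step 16
Reactants: 21 2-{3-[(2E)-4-(TBSO)-3-methylbut-2-en-1-yl]-4-(methoxymethoxy)-5-(3-methylbut-2-en-1-yl)phenyl}-1,3-dioxolane
Product: 22 3-[(2E)-4-(TBSO)-3-methylbut-2-en-1-yl]-4-(methoxymethoxy)-5-(3-methylbut-2-en-1-yl)benzaldehyde
Conditions: PPTS (0.2 equiv), acetone/H2O 10:1, rt → 40 °C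
Reagents that add atoms: water, O
Why: Mild acid-catalysed acetal hydrolysis of the dioxolane of an electron-rich benzaldehyde is much faster than cleavage of the aryl MOM ether or the primary TBS ether.

**Fragment union and endgame**

Step 17
Reactants: 8 1-[6-hydroxy-3-methoxy-2,4-bis(methoxymethoxy)phenyl]ethan-1-one; 22 3-[(2E)-4-(TBSO)-3-methylbut-2-en-1-yl]-4-(methoxymethoxy)-5-(3-methylbut-2-en-1-yl)benzaldehyde
Product: 24 (2E)-3-Ar-1-[6-hydroxy-3-methoxy-2,4-bis(methoxymethoxy)phenyl]prop-2-en-1-one, via aldol adduct 23 (not isolated)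
Conditions: KOH (50% aq, 10 equiv), EtOH, rt, 48 h; neutralise with aq NH4Cl
Reagents that add atoms: none
Why: Intermolecular Claisen–Schmidt crossed aldol condensation: the methyl ketone enolate adds to the non-enolisable aldehyde and E1cB dehydration gives the conjugated (E)-chalcone, forming the future C2–C3 bond.

Step 18
Reactants: 24 (2E)-3-Ar-1-[6-hydroxy-3-methoxy-2,4-bis(methoxymethoxy)phenyl]prop-2-en-1-one
Product: 26 2-Ar-3-hydroxy-6-methoxy-5,7-bis(methoxymethoxy)-4H-chromen-4-one, via dihydroflavonol 25 (not isolated)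
Conditions: 30% H2O2 (5 equiv), aq NaOH (2 M, 5 equiv), MeOH/THF, 0 °C → rt; aq NH4Cl
Reagents that add atoms: hydrogen peroxide, OO
Why: Algar–Flynn–Oyamada reaction: the 2'-phenoxide cyclises onto the enone with oxygenation by hydroperoxide to the dihydroflavonol, which is oxidised further in the flask to the flavonol, while the isolated trisubstituted alkenes are inert to nucleophilic peroxide.

Step 19
Reactants: 26 2-Ar-3-hydroxy-6-methoxy-5,7-bis(methoxymethoxy)-4H-chromen-4-one
Product: 27 2-Ar-3,6-dimethoxy-5,7-bis(methoxymethoxy)-4H-chromen-4-one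
Conditions: MeI (3 equiv), K2CO3 (3 equiv), acetone, reflux
Reagents that add atoms: iodomethane, CI
Why: Williamson O-methylation of the acidic 3-OH, the only free hydroxyl in the molecule.

Step 20
Reactants: 27 2-Ar-3,6-dimethoxy-5,7-bis(methoxymethoxy)-4H-chromen-4-one
Product: 28 dodoviscin G, 5,7-dihydroxy-2-{4-hydroxy-3-[(2E)-4-hydroxy-3-methylbut-2-en-1-yl]-5-(3-methylbut-2-en-1-yl)phenyl}-3,6-dimethoxy-4H-chromen-4-one
Conditions: HCl (1.25 M in MeOH), THF, rt (40 °C only if needed)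
Reagents that add atoms: none
Why: Acid-catalysed acetal solvolysis removes the three MOM ethers and methanolysis removes the TBS ether in one operation, under acid dilute enough that the prenyl alkene is not protonated and the primary allylic alcohol does not ionise.

**Compound list**
1 | 2-methoxybenzene-1,3-diol | COc1c(O)cccc1O | starting material
2 | 2-methoxy-1,3-bis(methoxymethoxy)benzene | COCOc1cccc(OCOC)c1OC | intermediate
3 | 2-[4-methoxy-3,5-bis(methoxymethoxy)phenyl]-4,4,5,5-tetramethyl-1,3,2-dioxaborolane | COCOc1cc(B2OC(C)(C)C(C)(C)O2)cc(OCOC)c1OC | intermediate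
4 | 4-methoxy-3,5-bis(methoxymethoxy)phenol | COCOc1cc(O)cc(OCOC)c1OC | intermediate
5 | 5-(benzyloxy)-2-methoxy-1,3-bis(methoxymethoxy)benzene | COCOc1cc(OCc2ccccc2)cc(OCOC)c1OC | intermediate
6 | [6-(benzyloxy)-3-methoxy-2,4-bis(methoxymethoxy)phenyl]lithium | [Li]c1c(OCc2ccccc2)cc(OCOC)c(OC)c1OCOC | intermediate (not isolated)
7 | 1-[6-(benzyloxy)-3-methoxy-2,4-bis(methoxymethoxy)phenyl]ethan-1-one | CC(=O)c1c(OCc2ccccc2)cc(OCOC)c(OC)c1OCOC | intermediate
8 | 1-[6-hydroxy-3-methoxy-2,4-bis(methoxymethoxy)phenyl]ethan-1-one | CC(=O)c1c(O)cc(OCOC)c(OC)c1OCOC | intermediate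
9 | 3-bromo-4-hydroxybenzaldehyde | O=Cc1ccc(O)c(Br)c1 | starting material
10 | 3-bromo-4-(prop-2-en-1-yloxy)benzaldehyde | O=Cc1ccc(OCC=C)c(Br)c1 | intermediate
11 | 3-bromo-4-hydroxy-5-(prop-2-en-1-yl)benzaldehyde | O=Cc1cc(Br)c(O)c(CC=C)c1 | intermediate
12 | 3-bromo-4-(methoxymethoxy)-5-(prop-2-en-1-yl)benzaldehyde | O=Cc1cc(Br)c(OCOC)c(CC=C)c1 | intermediate
13 | 2-[3-bromo-4-(methoxymethoxy)-5-(prop-2-en-1-yl)phenyl]-1,3-dioxolane | C=CCc1cc(C2OCCO2)cc(Br)c1OCOC | intermediate
14 | 3-[3-bromo-5-(1,3-dioxolan-2-yl)-2-(methoxymethoxy)phenyl]propane-1,2-diol (racemic) | OCC(O)Cc1cc(C2OCCO2)cc(Br)c1OCOC | intermediate (not isolated)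
15 | 2-[3-bromo-5-(1,3-dioxolan-2-yl)-2-(methoxymethoxy)phenyl]acetaldehyde | O=CCc1cc(C2OCCO2)cc(Br)c1OCOC | intermediate
16 | ethyl (2E)-4-[3-bromo-5-(1,3-dioxolan-2-yl)-2-(methoxymethoxy)phenyl]-2-methylbut-2-enoate | CCOC(=O)/C(C)=C/Cc1cc(C2OCCO2)cc(Br)c1OCOC | intermediate
17 | (2E)-4-[3-bromo-5-(1,3-dioxolan-2-yl)-2-(methoxymethoxy)phenyl]-2-methylbut-2-en-1-ol | OC/C(C)=C/Cc1cc(C2OCCO2)cc(Br)c1OCOC | intermediate
18 | tert-butyl{[(2E)-4-[3-bromo-5-(1,3-dioxolan-2-yl)-2-(methoxymethoxy)phenyl]-2-methylbut-2-en-1-yl]oxy}dimethylsilane | CC(C)(C)[Si](C)(C)OC/C(C)=C/Cc1cc(C2OCCO2)cc(Br)c1OCOC | intermediate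
19 | {3-[(2E)-4-(TBSO)-3-methylbut-2-en-1-yl]-5-(1,3-dioxolan-2-yl)-2-(methoxymethoxy)phenyl}lithium | [Li]c1cc(C2OCCO2)cc(C/C=C(\C)CO[Si](C)(C)C(C)(C)C)c1OCOC | intermediate (not isolated)
20 | {3-[(2E)-4-(TBSO)-3-methylbut-2-en-1-yl]-5-(1,3-dioxolan-2-yl)-2-(methoxymethoxy)phenyl}copper | [Cu]c1cc(C2OCCO2)cc(C/C=C(\C)CO[Si](C)(C)C(C)(C)C)c1OCOC | intermediate (not isolated)
21 | 2-{3-[(2E)-4-(TBSO)-3-methylbut-2-en-1-yl]-4-(methoxymethoxy)-5-(3-methylbut-2-en-1-yl)phenyl}-1,3-dioxolane | CC(C)=CCc1cc(C2OCCO2)cc(C/C=C(\C)CO[Si](C)(C)C(C)(C)C)c1OCOC | intermediate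
22 | 3-[(2E)-4-(TBSO)-3-methylbut-2-en-1-yl]-4-(methoxymethoxy)-5-(3-methylbut-2-en-1-yl)benzaldehyde | CC(C)=CCc1cc(C=O)cc(C/C=C(\C)CO[Si](C)(C)C(C)(C)C)c1OCOC | intermediate
23 | 3-Ar-3-hydroxy-1-[6-hydroxy-3-methoxy-2,4-bis(methoxymethoxy)phenyl]propan-1-one (racemic) | CC(C)=CCc1cc(C(O)CC(=O)c2c(O)cc(OCOC)c(OC)c2OCOC)cc(C/C=C(\C)CO[Si](C)(C)C(C)(C)C)c1OCOC | intermediate (not isolated)
24 | (2E)-3-Ar-1-[6-hydroxy-3-methoxy-2,4-bis(methoxymethoxy)phenyl]prop-2-en-1-one | CC(C)=CCc1cc(/C=C/C(=O)c2c(O)cc(OCOC)c(OC)c2OCOC)cc(C/C=C(\C)CO[Si](C)(C)C(C)(C)C)c1OCOC | intermediate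
25 | trans-2-Ar-3-hydroxy-6-methoxy-5,7-bis(methoxymethoxy)-2,3-dihydro-4H-chromen-4-one (racemic; the 2R,3R enantiomer is drawn) | COCOc1cc2O[C@H](c3cc(CC=C(C)C)c(OCOC)c(C/C=C(\C)CO[Si](C)(C)C(C)(C)C)c3)[C@@H](O)C(=O)c2c(OCOC)c1OC | intermediate (not isolated)
26 | 2-Ar-3-hydroxy-6-methoxy-5,7-bis(methoxymethoxy)-4H-chromen-4-one | COCOc1cc2oc(-c3cc(CC=C(C)C)c(OCOC)c(C/C=C(\C)CO[Si](C)(C)C(C)(C)C)c3)c(O)c(=O)c2c(OCOC)c1OC | intermediate
27 | 2-Ar-3,6-dimethoxy-5,7-bis(methoxymethoxy)-4H-chromen-4-one | COCOc1cc2oc(-c3cc(CC=C(C)C)c(OCOC)c(C/C=C(\C)CO[Si](C)(C)C(C)(C)C)c3)c(OC)c(=O)c2c(OCOC)c1OC | intermediate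
28 | dodoviscin G, 5,7-dihydroxy-2-{4-hydroxy-3-[(2E)-4-hydroxy-3-methylbut-2-en-1-yl]-5-(3-methylbut-2-en-1-yl)phenyl}-3,6-dimethoxy-4H-chromen-4-one | COc1c(O)cc2oc(-c3cc(CC=C(C)C)c(O)c(C/C=C(\C)CO)c3)c(OC)c(=O)c2c1O | target

**Totals**
Total step count: 20 (6 for the ring A ketone, 10 for the ring B aldehyde, 4 after union).
Longest linear sequence: 14 steps (steps 7–16, then 17–20).

**Three steps most likely to fail**

Step 18 (Algar–Flynn–Oyamada). A 6'-alkoxy group on the chalcone favours the competing 5-exo pathway to an aurone. The fallback sets out from chalcone 24 and comes back at flavonol 26, introducing the 3-oxygen by C–H lithiation instead of enone oxygenation. Chalcone 24 is cyclised by oxa-Michael addition (NaOAc, EtOH/H2O, reflux) to the racemic flavanone F2. This is dehydrogenated with IBX in DMSO at 70 °C to the flavone F3. Deprotonation at C3 with LiN(i-Pr)2 in THF at −78 °C gives the 3-lithioflavone F4, which is trapped with B(OMe)3 as the dimethyl flavon-3-ylboronate F5. Oxidation in the same flask with H2O2/NaOH at 0 °C gives 26.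

Step 15 (arylcopper prenylation). Possible problems are branched (reverse-prenyl) product, protonation of the aryllithium, or butylation. The fallback sets out from bromide 18 and comes back at 21, reversing the polarity of the coupling. Miyaura borylation of 18 (B2pin2, PdCl2(dppf), KOAc, 1,4-dioxane, 90 °C) gives the aryl pinacol boronate F1. Suzuki–Miyaura allylation of F1 with prenyl bromide (Pd(PPh3)4, K2CO3, THF/H2O, 60 °C) proceeds through a π-prenyl palladium species that couples at its less hindered terminus and gives the linear product 21.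

Step 20 (global acid deprotection). Possible problems are chroman formation from the prenyl group and the freed 4'-OH, or solvolysis of the allylic alcohol. The fallback sets out from 27 and comes back at 28, unmasking in two orthogonal stages without protic acid. Fluoride desilylation (TBAF, THF, 0 °C) gives the tris-MOM allylic alcohol F6. The aryl MOM ethers of F6 are then exchanged for silyl ethers with TMSOTf/2,2'-bipyridyl in CH3CN at 0 °C → rt, and water added at the end hydrolyses them to give 28.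

**Further compounds**
F1 | step 15 | 2-{3-[(2E)-4-(TBSO)-3-methylbut-2-en-1-yl]-5-(1,3-dioxolan-2-yl)-2-(methoxymethoxy)phenyl}-4,4,5,5-tetramethyl-1,3,2-dioxaborolane | CC(C)(C)[Si](C)(C)OC/C(C)=C/Cc1cc(C2OCCO2)cc(B2OC(C)(C)C(C)(C)O2)c1OCOC
F2 | step 18 | 2-Ar-6-methoxy-5,7-bis(methoxymethoxy)-2,3-dihydro-4H-chromen-4-one (racemic flavanone) | COCOc1cc2OC(c3cc(CC=C(C)C)c(OCOC)c(C/C=C(\C)CO[Si](C)(C)C(C)(C)C)c3)CC(=O)c2c(OCOC)c1OC
F3 | step 18 | 2-Ar-6-methoxy-5,7-bis(methoxymethoxy)-4H-chromen-4-one (flavone) | COCOc1cc2oc(-c3cc(CC=C(C)C)c(OCOC)c(C/C=C(\C)CO[Si](C)(C)C(C)(C)C)c3)cc(=O)c2c(OCOC)c1OC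
F4 | step 18 | [2-Ar-6-methoxy-5,7-bis(methoxymethoxy)-4-oxo-4H-chromen-3-yl]lithium | COCOc1cc2oc(-c3cc(CC=C(C)C)c(OCOC)c(C/C=C(\C)CO[Si](C)(C)C(C)(C)C)c3)c([Li])c(=O)c2c(OCOC)c1OC
F5 | step 18 | dimethyl [2-Ar-6-methoxy-5,7-bis(methoxymethoxy)-4-oxo-4H-chromen-3-yl]boronate | COCOc1cc2oc(-c3cc(CC=C(C)C)c(OCOC)c(C/C=C(\C)CO[Si](C)(C)C(C)(C)C)c3)c(B(OC)OC)c(=O)c2c(OCOC)c1OC
F6 | step 20 | 2-{3-[(2E)-4-hydroxy-3-methylbut-2-en-1-yl]-4-(methoxymethoxy)-5-(3-methylbut-2-en-1-yl)phenyl}-3,6-dimethoxy-5,7-bis(methoxymethoxy)-4H-chromen-4-one | COCOc1cc2oc(-c3cc(CC=C(C)C)c(OCOC)c(C/C=C(\C)CO)c3)c(OC)c(=O)c2c(OCOC)c1OC
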